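**Retrosynthetic overview** (numbering: lactone ring O1, C2–C6; side chain C1'–C10', C1' on C6, phenyl on C10')
1. The lactone is carried as its methyl acetal (a 6-methoxy-3,6-dihydro-2H-pyran) and unmasked last: acetal hydrolysis, then MnO2 oxidation of the allylic lactol.
2. Key disconnection C4'–C5': the primary C5'–B bond of a 1,2-bis(boronic ester) (boron on C5' and C6') is homologated by the sparteine-derived α-lithio benzoate of C4'; oxidation of both C–B bonds in the same flask gives the C4'/C6' syn-diol.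
3. Enabling feature: the syn-1,3-diol C4'(OH)–C5'H2–C6'(OH). The C5'–C6' pair maps onto a terminal alkene (diboration) and the C4' carbinol onto an ester-activated O–CH2 group; the only electrophilic ring atom (C2) is masked as an acetal so the ring survives the organolithium.
4. Fragment C5'–C10': Brown allylation (C8'), silylation, Pt-catalysed diboration (C6'). Fragment C2–C4': benzoate of but-3-yn-1-ol, formylation, asymmetric hetero-Diels–Alder reaction (C6), Lindlar reduction (Z-C1'=C2').
5. Ring order: the pyran ring is the only ring formed (step 6, [4+2] cycloaddition); it is kept to the end.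

Key step: step 8

Assumption: in the two catalyst-controlled steps (3 and 6) the ligand enantiomer named is the one expected to give the drawn configuration; the antipodal ligand is equally accessible and would be used without other change if the sense proved opposite.

Step 1
Reactants: 1 3-phenylpropanal
Product: 3 (R)-1-phenylhex-5-en-3-ol, via diisopinocampheylborinate 2 (not isolated)
Conditions: (−)-Ipc2B(allyl) (from (+)-α-pinene, 1 M in pentane), Et2O, −78 °C; then 3 M NaOH, 30% H2O2, 0 °C → rt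
Reagents that add atoms: (−)-B-allyldiisopinocampheylborane, C=CCB([C@@H]1C[C@@H]2C[C@H]([C@H]1C)C2(C)C)[C@@H]1C[C@@H]2C[C@H]([C@H]1C)C2(C)C
Why: Brown allylation through a chair six-membered transition state; the isopinocampheyl groups derived from (+)-α-pinene should direct the allyl group to the Si face of the aldehyde and set C8' as R.

Step 2
Reactants: 3 (R)-1-phenylhex-5-en-3-ol
Product: 4 (R)-triethyl[(1-phenylhex-5-en-3-yl)oxy]silane
Conditions: TESCl, imidazole, CH2Cl2, 0 °C → rt
Reagents that add atoms: chlorotriethylsilane, CC[Si](Cl)(CC)CC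
Why: Standard silylation of a secondary alcohol; the TES ether removes the acidic proton before the organolithium step and falls off under the final mild acid.

Step 3
Reactants: 4 (R)-triethyl[(1-phenylhex-5-en-3-yl)oxy]silane
Product: 5 2,2'-[(2R,4R)-6-phenyl-4-(triethylsilyloxy)hexane-1,2-diyl]bis(4,4,5,5-tetramethyl-1,3,2-dioxaborolane)
Conditions: B2pin2, Pt(dba)3 (3 mol%), (R,R)-3,5-diisopropylphenyl-TADDOL phenylphosphonite (6 mol%), THF, 60 °C
Reagents that add atoms: bis(pinacolato)diboron, CC1(C)OB(B2OC(C)(C)C(C)(C)O2)OC1(C)C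
Why: Enantioselective alkene 1,2-diboration (oxidative addition of B–B to zerovalent platinum, alkene insertion, reductive elimination, overall syn addition); the chiral phosphonite should control the alkene face and set C6', with the remote C8' centre expected to have little influence.

Step 4
Reactants: 6 but-3-yn-1-ol
Product: 7 but-3-yn-1-yl 2,4,6-tri(propan-2-yl)benzoate
Conditions: 2,4,6-triisopropylbenzoyl chloride, Et3N, DMAP (cat.), CH2Cl2, rt → 40 °C
Reagents that add atoms: 2,4,6-triisopropylbenzoyl chloride, CC(C)c1cc(C(C)C)c(C(=O)Cl)c(C(C)C)c1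
Why: Acylation of a primary alcohol; the hindered benzoate resists nucleophilic attack and later serves as directing and leaving group at C4'.

Step 5
Reactants: 7 but-3-yn-1-yl 2,4,6-tri(propan-2-yl)benzoate
Product: 10 5-oxopent-3-yn-1-yl 2,4,6-tri(propan-2-yl)benzoate, via lithium acetylide 8 (not isolated), via lithium hemiaminal alkoxide 9 (not isolated)
Conditions: nBuLi (1.05 equiv), THF, −78 °C; DMF, −78 → 0 °C; inverse quench into cold aq. KH2PO4/MTBE
Reagents that add atoms: N,N-dimethylformamide, CN(C)C=O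
Why: Formylation of a lithium acetylide with DMF; the terminal alkyne C–H is far more acidic than any other site and the hindered ester is not attacked, while the buffered inverse quench should avoid amine addition to the ynal.

Step 6
Reactants: 10 5-oxopent-3-yn-1-yl 2,4,6-tri(propan-2-yl)benzoate; 11 (E)-1-methoxybuta-1,3-diene
Product: 12 4-[(2S,6R)-6-methoxy-3,6-dihydro-2H-pyran-2-yl]but-3-yn-1-yl 2,4,6-tri(propan-2-yl)benzoate (2,6-cis)
Conditions: (L)CrCl (3 mol%; L = dianion of the Schiff base of 3-(1-adamantyl)-2-hydroxy-5-methylbenzaldehyde and (1S,2R)-1-aminoindan-2-ol, trivalent chromium), 4 Å MS, diene (2 equiv), neat, rt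
Reagents that add atoms: none
Why: Catalytic asymmetric hetero-Diels–Alder reaction of an ynal activated by the chiral Lewis acid; the endo [4+2] addition should give the 2,6-cis acetal and the catalyst controls the aldehyde face, setting the future lactone C6 (S).

Step 7
Reactants: 12 4-[(2S,6R)-6-methoxy-3,6-dihydro-2H-pyran-2-yl]but-3-yn-1-yl 2,4,6-tri(propan-2-yl)benzoate
Product: 13 (3Z)-4-[(2S,6R)-6-methoxy-3,6-dihydro-2H-pyran-2-yl]but-3-en-1-yl 2,4,6-tri(propan-2-yl)benzoate
Conditions: H2 (1 atm), Pd/CaCO3 poisoned with Pb(OAc)2 (Lindlar catalyst), quinoline, EtOAc, rt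
Reagents that add atoms: none
Why: Lindlar semihydrogenation; syn delivery of hydrogen to the alkyne should give the Z-C1'=C2' alkene, and the ring alkene is expected to react much more slowly.

Step 8
Reactants: 13 (3Z)-4-[(2S,6R)-6-methoxy-3,6-dihydro-2H-pyran-2-yl]but-3-en-1-yl 2,4,6-tri(propan-2-yl)benzoate; 5 2,2'-[(2R,4R)-6-phenyl-4-(triethylsilyloxy)hexane-1,2-diyl]bis(4,4,5,5-tetramethyl-1,3,2-dioxaborolane)
Product: 17 (3R,5R,7R,9Z)-10-[(2S,6R)-6-methoxy-3,6-dihydro-2H-pyran-2-yl]-1-phenyl-3-(triethylsilyloxy)dec-9-ene-5,7-diol, via lithiated benzoate 14 (not isolated), via boronate complex 15 (not isolated), via 1,3-bis(boronic ester) 16 (not isolated)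
Conditions: 13 (1.3 equiv), sBuLi (1.25 equiv), (−)-sparteine (1.3 equiv), Et2O, −78 °C, 5 h; add 5 (1.0 equiv) in Et2O, −78 °C, 2 h; then 35 °C, 12 h; then THF, 2 M NaOH, 30% H2O2, 0 °C → rt
Reagents that add atoms: hydrogen peroxide, OO
Why: Sparteine-mediated asymmetric α-lithiation of the hindered benzoate removes the pro-S hydrogen at C4' to give configurationally stable 14, which borylates the primary boron (on C5') of 5 with retention to give ate complex 15; the C5' methylene then migrates from boron to C4' antiperiplanar to the departing triisopropylbenzoate (1,2-metallate rearrangement, inversion at C4') to give 16, and alkaline hydrogen peroxide converts both C–B bonds into C–O bonds with retention. The closest known reaction type is the lithiation–borylation homologation of 1,2-bis(boronic esters) with lithiated benzoates or carbamates, followed by oxidation to 1,3-diols. No ring is closed in this step. The new stereocentre C4' (R) is set by reagent control from (−)-sparteine through the stereospecific retention–inversion–retention sequence, while C6' is carried unchanged from the diboration, so the syn C4'/C6' and anti C6'/C8' relationships follow. The step needs boron-site selectivity (primary over secondary boronic ester), which the steric difference between the CH2–B and CH–B groups of 5 should secure. It also needs deprotonation at O–CH2 rather than at the allylic or acetal C–H bonds, which precomplexation of sBuLi/sparteine to the benzoate carbonyl in Et2O at −78 °C should secure; the acetal-masked lactone offers no electrophilic carbonyl.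

Step 9
Reactants: 17 (3R,5R,7R,9Z)-10-[(2S,6R)-6-methoxy-3,6-dihydro-2H-pyran-2-yl]-1-phenyl-3-(triethylsilyloxy)dec-9-ene-5,7-diol
Product: 18 (6S)-6-[(1Z,4R,6S,8R)-4,6,8-trihydroxy-10-phenyldec-1-en-1-yl]-5,6-dihydro-2H-pyran-2-ol (mixture of anomers)
Conditions: 0.5 M aq. HCl, THF, 0 °C → rt
Reagents that add atoms: water, O
Why: Acid hydrolysis of the allylic mixed acetal through the conjugated oxocarbenium ion, with acid cleavage of the TES ether in the same operation; no stereocentre of the target is touched.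

Step 10
Reactants: 18 (6S)-6-[(1Z,4R,6S,8R)-4,6,8-trihydroxy-10-phenyldec-1-en-1-yl]-5,6-dihydro-2H-pyran-2-ol
Product: 19 (6S)-6-[(1Z,4R,6S,8R)-4,6,8-trihydroxy-10-phenyldec-1-en-1-yl]-5,6-dihydro-2H-pyran-2-one
Conditions: MnO2 (activated, 20 equiv), EtOAc, rt
Reagents that add atoms: none
Why: Chemoselective MnO2 oxidation of an allylic lactol to the α,β-unsaturated δ-lactone; the three other carbinols are non-allylic secondary alcohols and should not react.

**Compound list**
1 | 3-phenylpropanal | O=CCCc1ccccc1 | starting material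
2 | (3R)-1-phenylhex-5-en-3-yl diisopinocampheylborinate | C=CC[C@@H](CCc1ccccc1)OB([C@@H]1C[C@@H]2C[C@H]([C@H]1C)C2(C)C)[C@@H]1C[C@@H]2C[C@H]([C@H]1C)C2(C)C | intermediate
3 | (R)-1-phenylhex-5-en-3-ol | C=CC[C@H](O)CCc1ccccc1 | intermediate
4 | (R)-triethyl[(1-phenylhex-5-en-3-yl)oxy]silane | C=CC[C@H](O[Si](CC)(CC)CC)CCc1ccccc1 | intermediate
5 | 2,2'-[(2R,4R)-6-phenyl-4-(triethylsilyloxy)hexane-1,2-diyl]bis(4,4,5,5-tetramethyl-1,3,2-dioxaborolane) | CC1(C)OB(C[C@@H](B2OC(C)(C)C(C)(C)O2)C[C@H](O[Si](CC)(CC)CC)CCc2ccccc2)OC1(C)C | intermediate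
6 | but-3-yn-1-ol | C#CCCO | starting material
7 | but-3-yn-1-yl 2,4,6-tri(propan-2-yl)benzoate | C#CCCOC(=O)c1c(C(C)C)cc(C(C)C)cc1C(C)C | intermediate
8 | lithium acetylide of 7 | [Li]C#CCCOC(=O)c1c(C(C)C)cc(C(C)C)cc1C(C)C | intermediate
9 | lithium 1-(dimethylamino)-5-[2,4,6-tri(propan-2-yl)benzoyloxy]pent-2-yn-1-olate | [Li]OC(N(C)C)C#CCCOC(=O)c1c(C(C)C)cc(C(C)C)cc1C(C)C | intermediate
10 | 5-oxopent-3-yn-1-yl 2,4,6-tri(propan-2-yl)benzoate | O=CC#CCCOC(=O)c1c(C(C)C)cc(C(C)C)cc1C(C)C | intermediate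
11 | (E)-1-methoxybuta-1,3-diene | CO/C=C/C=C | starting material
12 | 4-[(2S,6R)-6-methoxy-3,6-dihydro-2H-pyran-2-yl]but-3-yn-1-yl 2,4,6-tri(propan-2-yl)benzoate | CO[C@H]1C=CC[C@@H](C#CCCOC(=O)c2c(C(C)C)cc(C(C)C)cc2C(C)C)O1 | intermediate
13 | (3Z)-4-[(2S,6R)-6-methoxy-3,6-dihydro-2H-pyran-2-yl]but-3-en-1-yl 2,4,6-tri(propan-2-yl)benzoate | CO[C@H]1C=CC[C@@H](/C=C\CCOC(=O)c2c(C(C)C)cc(C(C)C)cc2C(C)C)O1 | intermediate
14 | (1S,3Z)-1-lithio-4-[(2S,6R)-6-methoxy-3,6-dihydro-2H-pyran-2-yl]but-3-en-1-yl 2,4,6-tri(propan-2-yl)benzoate (sparteine complex) | CO[C@H]1C=CC[C@@H](/C=C\C[C@H]([Li])OC(=O)c2c(C(C)C)cc(C(C)C)cc2C(C)C)O1 | intermediate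
15 | lithium boronate complex: the C5' boron of 5 bonded to C4' of 14, benzoate still on C4' | [Li+].CO[C@H]1C=CC[C@@H](/C=C\C[C@H]([B-]2(C[C@@H](B3OC(C)(C)C(C)(C)O3)C[C@H](O[Si](CC)(CC)CC)CCc3ccccc3)OC(C)(C)C(C)(C)O2)OC(=O)c2c(C(C)C)cc(C(C)C)cc2C(C)C)O1 | intermediate
16 | 1,3-bis(pinacol boronic ester) with boron on C4' and C6' of the joined chain (C–B bonds configured as the C–O bonds of 17) | CO[C@H]1C=CC[C@@H](/C=C\C[C@@H](B2OC(C)(C)C(C)(C)O2)C[C@@H](B2OC(C)(C)C(C)(C)O2)C[C@H](O[Si](CC)(CC)CC)CCc2ccccc2)O1 | intermediate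
17 | (3R,5R,7R,9Z)-10-[(2S,6R)-6-methoxy-3,6-dihydro-2H-pyran-2-yl]-1-phenyl-3-(triethylsilyloxy)dec-9-ene-5,7-diol | CO[C@H]1C=CC[C@@H](/C=C\C[C@@H](O)C[C@@H](O)C[C@H](O[Si](CC)(CC)CC)CCc2ccccc2)O1 | intermediate
18 | (6S)-6-[(1Z,4R,6S,8R)-4,6,8-trihydroxy-10-phenyldec-1-en-1-yl]-5,6-dihydro-2H-pyran-2-ol (anomer mixture) | OC1C=CC[C@@H](/C=C\C[C@@H](O)C[C@@H](O)C[C@H](O)CCc2ccccc2)O1 | intermediate
19 | (6S)-6-[(1Z,4R,6S,8R)-4,6,8-trihydroxy-10-phenyldec-1-en-1-yl]-5,6-dihydro-2H-pyran-2-one | O=C1C=CC[C@@H](/C=C\C[C@@H](O)C[C@@H](O)C[C@H](O)CCc2ccccc2)O1 | target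

**Step count**
Total step count: 10. Longest linear sequence: 7 steps (steps 4–10, from but-3-yn-1-ol); the other branch is steps 1–3.

**Steps most likely to fail**

1. Step 8. What may go wrong: deprotonation of 13 away from the O–CH2 group (allylic C3'–H, ring C6–H or acetal C–H) competing with the directed α-lithiation, borylation at the secondary boron, or sluggish 1,2-migration, each eroding conversion or stereochemical fidelity at C4'. The fallback forms the same C4'–C5' bond by a 1,5-anti boron aldol reaction; it sets out from 3 and 13 and comes back to the route at 18. From 3, 4-methoxybenzyl trichloroacetimidate with catalytic camphorsulfonic acid gives (R)-1-[(4-methoxybenzyl)oxy]-1-(2-phenylethyl)but-3-ene, i.e. the PMB ether of 3 F1, and Wacker oxidation (PdCl2, CuCl, O2, DMF/H2O) gives (R)-4-[(4-methoxybenzyl)oxy]-6-phenylhexan-2-one F2. From 13, LiAlH4 (THF, 0 °C → rt) removes the benzoate to give (3Z)-4-[(2S,6R)-6-methoxy-3,6-dihydro-2H-pyran-2-yl]but-3-en-1-ol F3, and Dess–Martin periodinane gives the β,γ-unsaturated aldehyde (3Z)-4-[(2S,6R)-6-methoxy-3,6-dihydro-2H-pyran-2-yl]but-3-enal F4, to be used at once. The dibutylboron enolate of F2 (Bu2BOTf, iPr2NEt, Et2O, −78 °C) should add to F4 with 1,5-anti induction from the β-PMB ether to give (3R,7R,9Z)-7-hydroxy-3-[(4-methoxybenzyl)oxy]-10-[(2S,6R)-6-methoxy-3,6-dihydro-2H-pyran-2-yl]-1-phenyldec-9-en-5-one F5. Narasaka–Prasad reduction (Et2BOMe, NaBH4, THF/MeOH, −78 °C) should give the syn-diol (3R,5R,7R,9Z)-3-[(4-methoxybenzyl)oxy]-10-[(2S,6R)-6-methoxy-3,6-dihydro-2H-pyran-2-yl]-1-phenyldec-9-ene-5,7-diol F6. DDQ (CH2Cl2/pH 7 buffer) removes the PMB group to give (3R,5S,7R,9Z)-10-[(2S,6R)-6-methoxy-3,6-dihydro-2H-pyran-2-yl]-1-phenyldec-9-ene-3,5,7-triol F7, and aqueous HCl/THF hydrolyses the acetal of F7 to 18.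

2. Step 3. What may go wrong: insufficient catalyst control of the alkene face (mismatch with the C8' centre or opposite sense), giving a mixture of C6' epimers that would be carried into the key step. The fallback builds the two C–B bonds one at a time; it sets out from 4 and comes back at 5. Cross-metathesis of 4 with vinylboronic acid pinacol ester (second-generation Grubbs catalyst, CH2Cl2, 40 °C) gives (R,E)-triethyl{[1-phenyl-6-(4,4,5,5-tetramethyl-1,3,2-dioxaborolan-2-yl)hex-5-en-3-yl]oxy}silane F8. Copper-catalysed enantioselective protoboration of this alkenyl boronate (CuCl, chiral N-heterocyclic carbene ligand, NaOtBu, B2pin2, MeOH, THF) places the second boron on C6' and gives 5.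

3. Step 9. What may go wrong: under aqueous acid the lactol can open to the (Z)-5-hydroxy-enal, which may isomerise to the (E)-enal or eliminate across the allylic C6–O bond before it is oxidised, and the polar tetraol lactol may be lost on purification. The fallback avoids the free lactol; it sets out from 17 and comes back at 19. 2,2-Dimethoxypropane with catalytic PPTS (CH2Cl2, rt) gives the acetonide of 17 spanning O4' and O6' F9. Pyridinium chlorochromate, [C5H5NH][CrO3Cl], with NaOAc in CH2Cl2 oxidises the cyclic allylic acetal directly to the protected lactone, the 4',6'-acetonide 8'-TES ether of 19 F10. Aqueous HF in MeCN (0 °C → rt) removes acetonide and TES to give 19.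

**Further compounds**
F1 | step 8 | (R)-1-methoxy-4-{[(1-phenylhex-5-en-3-yl)oxy]methyl}benzene | C=CC[C@H](OCc1ccc(OC)cc1)CCc1ccccc1
F2 | step 8 | (R)-4-[(4-methoxybenzyl)oxy]-6-phenylhexan-2-one | CC(=O)C[C@H](OCc1ccc(OC)cc1)CCc1ccccc1
F3 | step 8 | (3Z)-4-[(2S,6R)-6-methoxy-3,6-dihydro-2H-pyran-2-yl]but-3-en-1-ol | CO[C@H]1C=CC[C@@H](/C=C\CCO)O1
F4 | step 8 | (3Z)-4-[(2S,6R)-6-methoxy-3,6-dihydro-2H-pyran-2-yl]but-3-enal | CO[C@H]1C=CC[C@@H](/C=C\CC=O)O1
F5 | step 8 | (3R,7R,9Z)-7-hydroxy-3-[(4-methoxybenzyl)oxy]-10-[(2S,6R)-6-methoxy-3,6-dihydro-2H-pyran-2-yl]-1-phenyldec-9-en-5-one | CO[C@H]1C=CC[C@@H](/C=C\C[C@@H](O)CC(=O)C[C@H](OCc2ccc(OC)cc2)CCc2ccccc2)O1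
F6 | step 8 | (3R,5R,7R,9Z)-3-[(4-methoxybenzyl)oxy]-10-[(2S,6R)-6-methoxy-3,6-dihydro-2H-pyran-2-yl]-1-phenyldec-9-ene-5,7-diol | CO[C@H]1C=CC[C@@H](/C=C\C[C@@H](O)C[C@@H](O)C[C@H](OCc2ccc(OC)cc2)CCc2ccccc2)O1
F7 | step 8 | (3R,5S,7R,9Z)-10-[(2S,6R)-6-methoxy-3,6-dihydro-2H-pyran-2-yl]-1-phenyldec-9-ene-3,5,7-triol | CO[C@H]1C=CC[C@@H](/C=C\C[C@@H](O)C[C@@H](O)C[C@H](O)CCc2ccccc2)O1
F8 | step 3 | (R,E)-triethyl{[1-phenyl-6-(4,4,5,5-tetramethyl-1,3,2-dioxaborolan-2-yl)hex-5-en-3-yl]oxy}silane | CC1(C)OB(/C=C/C[C@H](O[Si](CC)(CC)CC)CCc2ccccc2)OC1(C)C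
F9 | step 9 | acetonide of 17 (cis-2,2-dimethyl-1,3-dioxane across O4' and O6', TES on O8', methyl acetal retained) | CO[C@H]1C=CC[C@@H](/C=C\C[C@@H]2C[C@H](C[C@H](O[Si](CC)(CC)CC)CCc3ccccc3)OC(C)(C)O2)O1
F10 | step 9 | 4',6'-acetonide 8'-triethylsilyl ether of 19 | O=C1C=CC[C@@H](/C=C\C[C@@H]2C[C@H](C[C@H](O[Si](CC)(CC)CC)CCc3ccccc3)OC(C)(C)O2)O1
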